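The chain C2(=O)-C3-C3'-C2'(=O) that runs through both pyranone rings is the carbon skeleton of succinic acid. Each inner carbon is the alpha carbon of a lactonised o-hydroxycinnamate: C3=C4 in unit A (the 7-hydroxy-6,8-dimethoxycoumarin) and C3'=C4' in unit B (the 6,7-dihydroxycoumarin). The C3-C3' bond is therefore bought, not made.
Last skeletal disconnection: pyranone ring B is opened at C3'=C4' and O1'-C2'. This gives the 7-O-benzyl coumarin-A 3-acetic acid and 2,4,5-trihydroxybenzaldehyde (Perkin-Oglialoro condensation, then lactonisation).
Pyranone ring A is opened the same way at C3=C4 and O1-C2, giving 4-(benzyloxy)-2-hydroxy-3,5-dimethoxybenzaldehyde and succinic anhydride.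
That salicylaldehyde comes from syringaldehyde by O-benzylation, bromination ortho to the formyl group, borylation and boronate oxidation (this oxygen becomes O1).
Ring order: both benzene rings are bought, pyranone A closes first (step 5) and pyranone B second (step 6). Hydrogenolysis and acidic acetate methanolysis finish the synthesis.

Key step: step 6

Remark: the target has no stereocentre. The C3-C3' axis is flanked only by H4, H4' and the two lactone carbonyls, so free rotation is assumed and no stereocontrol is planned.

Step 1
Reactants: 1 syringaldehyde (4-hydroxy-3,5-dimethoxybenzaldehyde)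
Product: 2 4-(benzyloxy)-3,5-dimethoxybenzaldehyde
Conditions: BnBr, K2CO3, DMF, 60 °C
Reagents that add atoms: benzyl bromide, BrCc1ccccc1
Why: Williamson ether synthesis, in which the acidic phenoxide para to the formyl group is alkylated by benzyl bromide while the aldehyde and methyl ethers are inert to K2CO3.

Step 2
Reactants: 2 4-(benzyloxy)-3,5-dimethoxybenzaldehyde
Product: 3 4-(benzyloxy)-2-bromo-3,5-dimethoxybenzaldehyde
Conditions: NBS (1.05 equiv), MeCN, 40 °C, dark
Reagents that add atoms: N-bromosuccinimide, O=C1CCC(=O)N1Br
Why: Electrophilic aromatic bromination, in which the equivalent positions C2 and C6 each lie ortho to one methoxy group and para to the other, so a single monobromide is expected as with 3,4,5-trimethoxybenzaldehyde, while the polar solvent and exclusion of light hold back radical attack at the benzylic CH2.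

Step 3
Reactants: 3 4-(benzyloxy)-2-bromo-3,5-dimethoxybenzaldehyde
Product: 4 4-(benzyloxy)-3,5-dimethoxy-2-(4,4,5,5-tetramethyl-1,3,2-dioxaborolan-2-yl)benzaldehyde
Conditions: B2pin2, Pd(dppf)Cl2 (5 mol %), KOAc, 1,4-dioxane, 90 °C
Reagents that add atoms: bis(pinacolato)diboron, CC1(C)OB(OC1(C)C)B1OC(C)(C)C(C)(C)O1
Why: Miyaura borylation, in which zerovalent palladium inserts into the C-Br bond activated by the ortho formyl group, acetate mediates the transfer of boron from B2pin2, and the weak base leaves the aldehyde and the benzyl ether untouched.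

Step 4
Reactants: 4 4-(benzyloxy)-3,5-dimethoxy-2-(4,4,5,5-tetramethyl-1,3,2-dioxaborolan-2-yl)benzaldehyde
Product: 5 4-(benzyloxy)-2-hydroxy-3,5-dimethoxybenzaldehyde
Conditions: 30% aq H2O2 (1.05 equiv), THF, NaH2PO4/Na2HPO4 buffer (pH 7), 0 °C to rt
Reagents that add atoms: hydrogen peroxide, OO
Why: Boronate oxidation (hydroperoxide adds to boron and the aryl group shifts to oxygen at the ipso carbon) is much faster than Dakin oxidation of the formyl group, so one equivalent of peroxide at neutral pH and low temperature should stop at the salicylaldehyde.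

Step 5
Reactants: 5 4-(benzyloxy)-2-hydroxy-3,5-dimethoxybenzaldehyde, 6 succinic anhydride
Product: 8 2-[7-(benzyloxy)-6,8-dimethoxy-2-oxo-2H-chromen-3-yl]acetic acid, via aryl hydrogen succinate 7 (not isolated)
Conditions: succinic anhydride (4 equiv), disodium succinate (1 equiv), neat melt, 175 °C, N2; acid-base work-up
Reagents that add atoms: none
Why: Perkin condensation in its coumarin form, in which the phenol opens the anhydride to 7, succinate enolises the CH2 alpha to the aryl ester, this carbon adds to the neighbouring formyl group through a six-membered ring rather than the seven-membered alternative, and dehydration gives pyranone ring A with the other CH2CO2H left at C3, while excess anhydride binds the water and keeps a second condensation of 8 with 5 down.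

Step 6
Reactants: 8 2-[7-(benzyloxy)-6,8-dimethoxy-2-oxo-2H-chromen-3-yl]acetic acid, 9 2,4,5-trihydroxybenzaldehyde
Product: 12 7-O-benzyl-6',7'-di-O-acetylarteminorin C, via mixed acetic anhydride 10 (not isolated), via 2,4,5-triacetoxybenzaldehyde 11 (not isolated)
Conditions: 9 (1.1 equiv), Ac2O (solvent), Et3N (4 equiv, added last), 110 °C, N2
Reagents that add atoms: acetic anhydride, CC(=O)OC(C)=O
Why: Ac2O turns acid 8 into the mixed anhydride 10 and aldehyde 9 into the triacetate 11, and Et3N then enolises the CH2 of 10, which is acidified by the acyl group and by allylic conjugation with C3=C4, so that the enolate adds to the formyl carbon of 11 (the future C4'). Acetylation of the aldol oxygen and E1cB loss of acetate install C3'=C4', while acyl exchange frees the oxygen ortho to the former formyl group (the future O1'), which attacks the activated C2' acyl carbon and expels acetate. The closest known reaction type is the Perkin-Oglialoro synthesis of 3-arylcoumarins from arylacetic acids and o-hydroxybenzaldehydes in Ac2O with an amine or acetate base, which is established for polyhydroxybenzaldehydes that emerge as acetoxycoumarins. Pyranone ring B closes by a 6-exo-trig acyl substitution (lactonisation) that is irreversible under the conditions and consumes the alkene isomer holding the aryl group cis to the acyl carbon, the other isomer being fed back by reversible conjugate addition of acetate. No stereocentre is formed, so only chemoselectivity is needed: cross-condensation is secured because 8 holds the only activated CH2 and no aldehyde while 9 holds the only aldehyde and no enolisable carbon, and the competing Perkin reaction of Ac2O itself is held back by the much lower acidity of its CH3 group. Peracetylation in the same flask masks the oxidation-prone 6',7'-catechol, and the benzyl ether, the methyl ethers and the lactone of ring A are inert to Ac2O and Et3N.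

Step 7
Reactants: 12 7-O-benzyl-6',7'-di-O-acetylarteminorin C
Product: 13 6',7'-di-O-acetylarteminorin C
Conditions: H2 (1 atm), 10% Pd/C, THF/EtOAc, rt, stopped after uptake of one equivalent
Reagents that add atoms: none
Why: Catalytic hydrogenolysis, in which the benzylic C-O bond is cleaved on palladium at atmospheric pressure faster than the trisubstituted, fully conjugated C3=C4 and C3'=C4' bonds are saturated, the acetates, lactones and methyl ethers are inert, and the diacetate is chosen as substrate because it should be the most soluble member of the series.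

Step 8
Reactants: 13 6',7'-di-O-acetylarteminorin C
Product: 14 arteminorin C
Conditions: HCl (1 M in MeOH), reflux, N2
Reagents that add atoms: none
Why: Acid-catalysed transesterification of the two aryl acetates with methanol, in which both pyranone lactones stay closed because a cis o-hydroxycinnamate recloses at once, and the acidic oxygen-free medium avoids the catechol oxidation that basic methanolysis would invite.

Compound list
1 | syringaldehyde (4-hydroxy-3,5-dimethoxybenzaldehyde) | COc1cc(C=O)cc(OC)c1O | starting material
2 | 4-(benzyloxy)-3,5-dimethoxybenzaldehyde | COc1cc(C=O)cc(OC)c1OCc1ccccc1 | intermediate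
3 | 4-(benzyloxy)-2-bromo-3,5-dimethoxybenzaldehyde | COc1cc(C=O)c(Br)c(OC)c1OCc1ccccc1 | intermediate
4 | 4-(benzyloxy)-3,5-dimethoxy-2-(4,4,5,5-tetramethyl-1,3,2-dioxaborolan-2-yl)benzaldehyde | COc1cc(C=O)c(B2OC(C)(C)C(C)(C)O2)c(OC)c1OCc1ccccc1 | intermediate
5 | 4-(benzyloxy)-2-hydroxy-3,5-dimethoxybenzaldehyde | COc1cc(C=O)c(O)c(OC)c1OCc1ccccc1 | intermediate
6 | succinic anhydride | O=C1CCC(=O)O1 | starting material
7 | 3-(benzyloxy)-6-formyl-2,4-dimethoxyphenyl hydrogen succinate (not isolated) | COc1cc(C=O)c(OC(=O)CCC(=O)O)c(OC)c1OCc1ccccc1 | intermediate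
8 | 2-[7-(benzyloxy)-6,8-dimethoxy-2-oxo-2H-chromen-3-yl]acetic acid | COc1cc2cc(CC(=O)O)c(=O)oc2c(OC)c1OCc1ccccc1 | intermediate
9 | 2,4,5-trihydroxybenzaldehyde | O=Cc1cc(O)c(O)cc1O | starting material
10 | acetic 2-[7-(benzyloxy)-6,8-dimethoxy-2-oxo-2H-chromen-3-yl]acetic anhydride (not isolated) | COc1cc2cc(CC(=O)OC(C)=O)c(=O)oc2c(OC)c1OCc1ccccc1 | intermediate
11 | 2,4,5-triacetoxybenzaldehyde (not isolated) | CC(=O)Oc1cc(OC(C)=O)c(OC(C)=O)cc1C=O | intermediate
12 | 7-O-benzyl-6',7'-di-O-acetylarteminorin C (7-(benzyloxy)-6,8-dimethoxy-2,2'-dioxo-2H,2'H-[3,3'-bichromene]-6',7'-diyl diacetate) | COc1cc2cc(-c3cc4cc(OC(C)=O)c(OC(C)=O)cc4oc3=O)c(=O)oc2c(OC)c1OCc1ccccc1 | intermediate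
13 | 6',7'-di-O-acetylarteminorin C (7-hydroxy-6,8-dimethoxy-2,2'-dioxo-2H,2'H-[3,3'-bichromene]-6',7'-diyl diacetate) | COc1cc2cc(-c3cc4cc(OC(C)=O)c(OC(C)=O)cc4oc3=O)c(=O)oc2c(OC)c1O | intermediate
14 | arteminorin C (6',7,7'-trihydroxy-6,8-dimethoxy-2H,2'H-[3,3'-bichromene]-2,2'-dione) | COc1cc2cc(-c3cc4cc(O)c(O)cc4oc3=O)c(=O)oc2c(OC)c1O | target

Total step count: 8
Longest linear sequence: 8 steps (1 to 14); 6 and 9 are bought and enter directly.

Steps most likely to fail

Step 6. In hot Ac2O/Et3N several things may go wrong. The aldehyde may close with acetate instead of with the acid partner. The acid component may be lost by decarboxylation. The electron-rich aldehyde may darken and polymerise. Early precipitation of a poorly soluble product may also stall conversion.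
The fallback forms the same two bonds in the opposite order and at room temperature. It sets out from 8 and 9 and comes back at 14.
- Benzylation of the two non-chelated hydroxy groups of 9 (BnBr 2 equiv, K2CO3, DMF, rt, N2) would give 4,5-bis(benzyloxy)-2-hydroxybenzaldehyde F1.
- Steglich esterification of 8 with this phenol (EDC, DMAP, CH2Cl2) would make O1'-C2' first and give the 2-formylaryl ester F2.
- DBU in MeCN at rt would then close ring B by intramolecular aldol condensation (C3'=C4') to give 7,6',7'-tri-O-benzylarteminorin C F3.
- Hydrogenolysis of all three benzyl ethers (H2, Pd/C, THF) returns to the route at 14.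

Step 5. At the melt temperature the product acid may condense a second time with unreacted 5. The electron-rich formyl group may react sluggishly, and decarboxylation or charring may erode the material.
The fallback replaces the four-carbon unit by a one-carbon homologation (Arndt-Eistert). It sets out from 5 and comes back at 8.
- Knoevenagel condensation and lactonisation with Meldrum's acid (piperidinium acetate, EtOH, reflux) would give 7-(benzyloxy)-6,8-dimethoxy-2-oxo-2H-chromene-3-carboxylic acid F4.
- Oxalyl chloride with catalytic DMF in CH2Cl2 would give the acid chloride F5.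
- Diazomethane with Et3N in Et2O/THF at 0 °C would give the diazoketone F6.
- Wolff rearrangement with catalytic AgO2CPh and Et3N in aqueous THF would pass through the ketene F7, which water captures to give 8.

Step 3. Slow boron transfer at a carbon flanked by a formyl and a methoxy group may let hydrodebromination and protodeborylation compete. The unprotected formyl group then has to face peroxide in step 4.
The fallback uses a masked aldehyde and main-group metalation. It sets out from 3 and comes back at 5, bypassing 4.
- Acetalisation (HC(OMe)3, cat. TsOH, MeOH, reflux) would give the dimethyl acetal F8.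
- Bromine-lithium exchange (n-BuLi, THF, -78 °C) would give the aryllithium F9.
- Trapping with B(OMe)3 would give the dimethyl arylboronate F10.
- H2O2 and aq NaOH at 0 °C would give the phenol acetal F11, with the aldehyde shielded from Dakin oxidation.
- Dilute HCl in THF releases the formyl group to give 5.

Further compounds
F1 | step 6 | 4,5-bis(benzyloxy)-2-hydroxybenzaldehyde | O=Cc1cc(OCc2ccccc2)c(OCc2ccccc2)cc1O
F2 | step 6 | 4,5-bis(benzyloxy)-2-formylphenyl 2-[7-(benzyloxy)-6,8-dimethoxy-2-oxo-2H-chromen-3-yl]acetate | COc1cc2cc(CC(=O)Oc3cc(OCc4ccccc4)c(OCc4ccccc4)cc3C=O)c(=O)oc2c(OC)c1OCc1ccccc1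
F3 | step 6 | 7,6',7'-tri-O-benzylarteminorin C | COc1cc2cc(-c3cc4cc(OCc5ccccc5)c(OCc5ccccc5)cc4oc3=O)c(=O)oc2c(OC)c1OCc1ccccc1
F4 | step 5 | 7-(benzyloxy)-6,8-dimethoxy-2-oxo-2H-chromene-3-carboxylic acid | COc1cc2cc(C(=O)O)c(=O)oc2c(OC)c1OCc1ccccc1
F5 | step 5 | 7-(benzyloxy)-6,8-dimethoxy-2-oxo-2H-chromene-3-carbonyl chloride | COc1cc2cc(C(=O)Cl)c(=O)oc2c(OC)c1OCc1ccccc1
F6 | step 5 | 7-(benzyloxy)-3-(2-diazoacetyl)-6,8-dimethoxy-2H-chromen-2-one | COc1cc2cc(C(=O)C=[N+]=[N-])c(=O)oc2c(OC)c1OCc1ccccc1
F7 | step 5 | [7-(benzyloxy)-6,8-dimethoxy-2-oxo-2H-chromen-3-yl]ketene | COc1cc2cc(C=C=O)c(=O)oc2c(OC)c1OCc1ccccc1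
F8 | step 3 | 4-(benzyloxy)-2-bromo-3,5-dimethoxybenzaldehyde dimethyl acetal | COC(OC)c1cc(OC)c(OCc2ccccc2)c(OC)c1Br
F9 | step 3 | [3-(benzyloxy)-6-(dimethoxymethyl)-2,4-dimethoxyphenyl]lithium | COC(OC)c1cc(OC)c(OCc2ccccc2)c(OC)c1[Li]
F10 | step 3 | dimethyl [3-(benzyloxy)-6-(dimethoxymethyl)-2,4-dimethoxyphenyl]boronate | COC(OC)c1cc(OC)c(OCc2ccccc2)c(OC)c1B(OC)OC
F11 | step 3 | 3-(benzyloxy)-6-(dimethoxymethyl)-2,4-dimethoxyphenol | COC(OC)c1cc(OC)c(OCc2ccccc2)c(OC)c1O
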